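The readings come from a simulation from invented constants; the scatter is artificial.

Every mole of D charged stays in the books: at any moment it stands as D, X, Z or Q, and these entries sum to the charge. D is the limiting reagent, so you keep the books in percent of the D charged, and the entry asked for is X.

| flask | D | G | temperature | remark | time |
|---|---|---|---|---|---|
| cedar | 5.5 mM | 1.5 equiv | −12 °C | run made earlier |  |
| larch | 22 mM | 1.5 equiv | 15 °C | run made earlier |  |
| blue | 11 mM | 1.50 equiv | 25 °C |  | 15 min |
| violet | 11 mM | 1.50 equiv | 0 °C |  | 15 min |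
| teal | 11 mM | 1.50 equiv | −25 °C |  | 15 min |
| ochre | 11 mM | 1.50 equiv |  | at −25 °C until 8.0 min, from then on at 25 °C | 15 min |

| run | time / min | X / % |
|---|---|---|
| cedar | 12.0 | 5.5 |
| cedar | 25.0 | 10.5 |
| cedar | 30.0 | 12.3 |
| cedar | 50.0 | 18.8 |
| cedar | 60.0 | 22.1 |
| larch | 1.33 | 23.0 |
| larch | 4.00 | 44.8 |
| larch | 6.00 | 52.8 |
| larch | 10.0 | 62.3 |
| larch | 15.0 | 67.1 |

(scatter of a reading: 0.3 percentage points)

- the flask that comes out highest in amount of X, in percent of the D charged, or "all alike" when all lie within 1.5 percentage points (blue / violet / teal / ochre / all alike)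
- X at the end, in percent of the D charged, blue
- X at the end, in percent of the D charged, violet
- X at the end, in percent of the D charged, teal
- X at the end, in percent of the D charged, ochre

- E is meant together with its J
- solid, in amounts per volume of the solution: J
- steps under discussion: D + G -> X + E; G + X -> Z + E; J <-> E; X <-> Q

Start with what has left D. If the first step has rate k·c_D·c_G, then with 1.50 equiv of G, integration ties the converted fraction x to N, the product of k, the starting c_D and the minutes: N = 2·ln[(3 − 2x)/(3(1 − x))].

I take early X as converted D. Cedar's 10.5% at 25.0 min then gives k = 0.558 M⁻¹ min⁻¹, and larch's 23.0% at 1.33 min gives 6.49 M⁻¹ min⁻¹. In logarithms, that is 1.07 powers of ten across the two temperatures, a slope of 2970 K against reciprocal temperature. This slope carries k to 14.4 M⁻¹ min⁻¹ at 25 °C, 1.76 M⁻¹ min⁻¹ at 0 °C and 0.142 M⁻¹ min⁻¹ at −25 °C.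

The quantity to carry is the exposure, N added up stretch by stretch over a flask's temperatures: teal has 0.0234, violet 0.291, blue 2.37 and ochre 1.12. Inverting the formula enters converted D as 3.40% for teal, 32.0% for violet, 87.2% for blue and 69.2% for ochre.

Next comes the share of converted D still standing as X. Larch's last reading has exposure 2.14, hence by the formula an estimated 85.2% converted against 67.1% of X, a share of 78.8%. Cedar's last reading gives 98.5%. I give the larch share to the two flasks that spend time at 25 °C and the cedar share to the two colder ones. My books close with X at 68.7% in blue, 31.5% in violet, 3.35% in teal and 54.5% in ochre, so blue leads.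

The forecast, whose figures differ from mine, names blue, with 66%, 30%, 3.4% and 56% in the same order, and says “Ochre is effectively 7 min at 25 °C”.

The flasks give X at 69.7% in blue, 30.6% in violet, 3.50% in teal and 58.0% in ochre, with blue highest.

    D + G → X + E (k = 15.0 M⁻¹ min⁻¹, Ea = 57.0 kJ mol⁻¹)
    G + X → Z + E (k = 0.890 M⁻¹ min⁻¹, Ea = 72.0 kJ mol⁻¹)
    J ⇌ E, rate k3*(cs3 - [E]) while solid is left; crystals form when [E] > cs3 (solubility = 0.210 mM, k = 1.40 min⁻¹)
    X ⇌ Q (K = 0.170, k = 0.240 min⁻¹, Ea = 90.0 kJ mol⁻¹, ΔH = −16.0 kJ mol⁻¹)
    (constants at 25 °C)

Blue's figure is a passing value, for its X reads 58.0% at 150 min. At a fixed temperature and charge, exposure grows in step with the minutes, so teal read at 1.0 h has 0.0934, which by the formula converts 12.5% of D. That reading of teal holds D at 87.1%.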